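**Assumption (one line):** atoms are labelled C1–C12 along the polypropionate chain of the target (C1 = lactone carbonyl, C2/C7 = the two fully substituted ring carbons, C12 = methyl on C11); the methyl ketal carbon C7 in 13, 14, 17 and 18 is drawn as the expected axial-OMe anomer, which is of no consequence because C7 becomes planar in step 11.

## Retrosynthetic overview

1. Target 20 ⇐ one-flask biomimetic closure of monocyclic 17: δ-lactonisation (O5→C1, auxiliary as leaving group), then ketal → tetrahydropyranyl oxocarbenium at C7 and capture by the C2 enol (sets C2 and C7).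
2. 17 ⇐ C4–C5 syn aldol of β-keto imide 16 with ketal aldehyde 14 (sets C4, C5).
3. 14 ⇐ C6–C7 bond: chiral titanium enolate of 11 + lactonium ion from acetoxy lactone 8 (sets C6).
4. 8 ⇐ methyl (R)-3-hydroxybutanoate by Fráter–Seebach / Claisen / syn reduction / Fráter–Seebach (all-anti C8–C11).
5. Ring order: tetrahydropyran (as δ-lactone 7, step 5) → C1/O5 δ-lactone → cyclohexanone (C2–C7), the last two in step 11.

## Route

Step 1
Reactants: 1 methyl (3R)-3-hydroxybutanoate
Product: 2 methyl (2R,3R)-3-hydroxy-2-methylbutanoate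
Conditions: LiN(i-Pr)2 (2.2 equiv), THF, −50 → −20 °C; MeI, −78 → 0 °C
Reagents that add atoms: iodomethane, CI
Why: Fráter–Seebach alkylation: the chelated lithium alkoxide–enolate is methylated anti to the C–O bond of the chelate, which sets C10 (anti, dr about 95:5).

Step 2
Reactants: 2 methyl (2R,3R)-3-hydroxy-2-methylbutanoate; 3 tert-butyl acetate
Product: 4 tert-butyl (4R,5R)-5-hydroxy-4-methyl-3-oxohexanoate
Conditions: 3 (4 equiv), LiN(i-Pr)2 (4 equiv), THF, −78 °C; then 2, −78 → −30 °C
Reagents that add atoms: none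
Why: crossed Claisen condensation: the preformed ester enolate first deprotonates the hydroxyl, then acylates at the methyl ester, and the product rests as its β-keto ester enolate, so the α-methyl centre is not epimerised.

Step 3
Reactants: 4 tert-butyl (4R,5R)-5-hydroxy-4-methyl-3-oxohexanoate
Product: 5 tert-butyl (3S,4R,5R)-3,5-dihydroxy-4-methylhexanoate
Conditions: Et2BOMe (1.1 equiv), THF–MeOH 4:1, −78 °C; NaBH4; then AcOH, MeOH co-evaporation
Reagents that add atoms: none
Why: Narasaka–Prasad reduction: the diethylboron chelate of the β-hydroxy ketone takes hydride by external axial attack and gives the 1,3-syn diol, which sets C9.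

Step 4
Reactants: 5 tert-butyl (3S,4R,5R)-3,5-dihydroxy-4-methylhexanoate
Product: 6 tert-butyl (2R,3R,4R,5R)-3,5-dihydroxy-2,4-dimethylhexanoate
Conditions: LiN(i-Pr)2 (3.3 equiv), THF–DMPU, −78 → −20 °C; MeI, −78 → −20 °C
Reagents that add atoms: iodomethane, CI
Why: second Fráter–Seebach alkylation: in the lithium dialkoxide–enolate the methyl group enters anti to the C3 oxygen, which sets C8 and completes the all-anti C8–C11 array.

Step 5
Reactants: 6 tert-butyl (2R,3R,4R,5R)-3,5-dihydroxy-2,4-dimethylhexanoate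
Product: 8 (3R,4R,5R,6R)-3,5,6-trimethyl-2-oxooxan-4-yl acetate, via hydroxy lactone 7 (not isolated)
Conditions: CF3CO2H, CH2Cl2, 0 → 23 °C; evaporate; then Ac2O, pyridine, DMAP (cat.), CH2Cl2, 23 °C
Reagents that add atoms: acetic anhydride, CC(=O)OC(C)=O
Why: acidolysis of the tert-butyl ester and δ-lactonisation (only the C11 hydroxyl can close a six-membered ring) build the future tetrahydropyran ring, and DMAP-catalysed acetylation then caps the axial C9 hydroxyl; no stereocentre is touched.

Step 6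
Reactants: 9 (4S)-4-benzyl-1,3-thiazolidine-2-thione; 10 propanoyl chloride
Product: 11 (4S)-4-benzyl-3-propanoyl-1,3-thiazolidine-2-thione
Conditions: Et3N (1.3 equiv), DMAP (cat.), CH2Cl2, 0 → 23 °C
Reagents that add atoms: none
Why: N-acylation of the thiazolidinethione auxiliary; no stereocentre is formed.

Step 7
Reactants: 8 (3R,4R,5R,6R)-3,5,6-trimethyl-2-oxooxan-4-yl acetate; 11 (4S)-4-benzyl-3-propanoyl-1,3-thiazolidine-2-thione
Product: 13 (4S)-4-benzyl-3-{(2R)-2-[(2R,3R,4R,5R,6R)-4-(acetyloxy)-2-methoxy-3,5,6-trimethyloxan-2-yl]propanoyl}-1,3-thiazolidine-2-thione, via lactonium tetrafluoroborate 12 (not isolated)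
Conditions: 8, Me3O+ BF4− (1.2 equiv), CH2Cl2, 23 °C; separately 11, TiCl4 (1.05 equiv), i-Pr2NEt (1.05 equiv), CH2Cl2, −78 → −40 °C; add 12, −78 → −20 °C; aq. NaHCO3
Reagents that add atoms: trimethyloxonium tetrafluoroborate, C[O+](C)C.F[B-](F)(F)F
Why: Proposed new method: Meerwein O-methylation turns the δ-lactone into a cyclic dialkoxycarbenium ion (the electrophile TiCl4 generates from orthoesters), and the chelated Z chlorotitanium enolate of 11 adds to it at carbon from the face anti to the benzyl group, which sets C6 and leaves C7 as a methyl ketal; the closest known reaction type is the Evans/Urpí addition of titanium enolates of N-acyl oxazolidinones and thiazolidinethiones to orthoformates, acetals and ketals.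

Step 8
Reactants: 13 (thioimide from step 7)
Product: 14 (2S)-2-[(2R,3R,4R,5R,6R)-4-(acetyloxy)-2-methoxy-3,5,6-trimethyloxan-2-yl]propanal
Conditions: i-Bu2AlH (1.1 equiv), CH2Cl2, −78 °C, 10 min; aq. potassium sodium tartrate
Reagents that add atoms: none
Why: partial reduction of the twisted, strongly activated N-acyl thiazolidinethione stops at the aluminium hemiaminal and releases the aldehyde on work-up (Crimmins-type auxiliary cleavage), faster than attack on the acetate; C6 is not epimerised under these non-basic conditions.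

Step 9
Reactants: 15 (4R)-4-benzyl-3-propanoyl-1,3-oxazolidin-2-one; 10 propanoyl chloride
Product: 16 (4R)-4-benzyl-3-[(2S)-2-methyl-3-oxopentanoyl]-1,3-oxazolidin-2-one
Conditions: LiN(i-Pr)2 (1.05 equiv), THF, −78 °C; then 10, −78 °C
Reagents that add atoms: none
Why: Evans C-acylation of the Z lithium enolate anti to the benzyl group gives the (2S) β-keto imide, whose C2–H is kinetically non-acidic (allylic 1,3-strain), so the centre holds.

Step 10
Reactants: 14 (ketal aldehyde); 16 (β-keto imide)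
Product: 17 (4R)-4-benzyl-3-[(2S,4S,5S,6S)-6-[(2S,3R,4R,5R,6R)-4-(acetyloxy)-2-methoxy-3,5,6-trimethyloxan-2-yl]-5-hydroxy-2,4-dimethyl-3-oxoheptanoyl]-1,3-oxazolidin-2-one
Conditions: 16, TiCl4 (1.1 equiv), i-Pr2NEt (1.2 equiv), CH2Cl2, −10 °C; then 14, −78 → −40 °C; aq. NH4Cl
Reagents that add atoms: none
Why: Evans β-keto imide titanium aldol: the chelated Z enolate reacts through a Zimmerman–Traxler chair in which the C2 stereocentre selects the enolate face, giving the syn,syn adduct (sets C4 and C5), and the anti-Felkin sense that Z enolates prefer with the α-methyl aldehyde (C5/C6 anti) is the matched one.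

Step 11
Reactants: 17 (aldol adduct)
Product: 20 CNP0257416.1 (target), via keto lactone 18 (not isolated), via oxocarbenium triflate 19 (not isolated)
Conditions: Sc(OSO2CF3)3 (0.2 equiv), 4 Å molecular sieves, CH2Cl2–MeCN 4:1, 0 → 23 °C
Reagents that add atoms: none
Why: Lewis-acid-catalysed acyl transfer from the chelated β-keto imide to O5 closes the δ-lactone (the auxiliary leaves like a thioester in a chain release), the same catalyst ionises the methyl ketal, and the enol of 18 attacks the tetrahydropyranyl oxocarbenium 19 through C2 (intramolecular C-glycosylation-type alkylation of a 1,3-dicarbonyl); the lactone tether fixes C2, and C6 fixes C7 because the C6 methyl eclipses the ring oxygen and attack comes anti to the axial C9 acetate.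

## Compound list

1 | methyl (3R)-3-hydroxybutanoate | C[C@@H](O)CC(=O)OC | starting material
2 | methyl (2R,3R)-3-hydroxy-2-methylbutanoate | C[C@@H](O)[C@@H](C)C(=O)OC | intermediate
3 | tert-butyl acetate | CC(=O)OC(C)(C)C | starting material
4 | tert-butyl (4R,5R)-5-hydroxy-4-methyl-3-oxohexanoate | C[C@@H](O)[C@@H](C)C(=O)CC(=O)OC(C)(C)C | intermediate
5 | tert-butyl (3S,4R,5R)-3,5-dihydroxy-4-methylhexanoate | C[C@@H](O)[C@@H](C)[C@@H](O)CC(=O)OC(C)(C)C | intermediate
6 | tert-butyl (2R,3R,4R,5R)-3,5-dihydroxy-2,4-dimethylhexanoate | C[C@@H](O)[C@@H](C)[C@@H](O)[C@@H](C)C(=O)OC(C)(C)C | intermediate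
7 | hydroxy lactone, (3R,4R,5S,6R)-4-hydroxy-3,5,6-trimethyloxan-2-one | C[C@H]1OC(=O)[C@H](C)[C@H](O)[C@@H]1C | intermediate
8 | (3R,4R,5R,6R)-3,5,6-trimethyl-2-oxooxan-4-yl acetate | C[C@H]1OC(=O)[C@H](C)[C@H](OC(C)=O)[C@@H]1C | intermediate
9 | (4S)-4-benzyl-1,3-thiazolidine-2-thione | S=C1SC[C@H](Cc2ccccc2)N1 | starting material
10 | propanoyl chloride | CCC(Cl)=O | starting material
11 | (4S)-4-benzyl-3-propanoyl-1,3-thiazolidine-2-thione | S=C1SC[C@H](Cc2ccccc2)N1C(=O)CC | intermediate
12 | lactonium tetrafluoroborate: O-methylated 8 (4-acetoxy-6-methoxy-2,3,5-trimethyl-3,4-dihydro-2H-pyran-1-ium, stereocentres as in 8) | C[C@H]1[O+]=C(OC)[C@H](C)[C@H](OC(C)=O)[C@@H]1C.F[B-](F)(F)F | intermediate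
13 | (4S)-4-benzyl-3-{(2R)-2-[(2R,3R,4R,5R,6R)-4-(acetyloxy)-2-methoxy-3,5,6-trimethyloxan-2-yl]propanoyl}-1,3-thiazolidine-2-thione | S=C1SC[C@H](Cc2ccccc2)N1C(=O)[C@H](C)[C@]3(OC)O[C@H](C)[C@@H](C)[C@@H](OC(C)=O)[C@H]3C | intermediate
14 | (2S)-2-[(2R,3R,4R,5R,6R)-4-(acetyloxy)-2-methoxy-3,5,6-trimethyloxan-2-yl]propanal | O=C[C@H](C)[C@]1(OC)O[C@H](C)[C@@H](C)[C@@H](OC(C)=O)[C@H]1C | intermediate
15 | (4R)-4-benzyl-3-propanoyl-1,3-oxazolidin-2-one | O=C1OC[C@@H](Cc2ccccc2)N1C(=O)CC | starting material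
16 | (4R)-4-benzyl-3-[(2S)-2-methyl-3-oxopentanoyl]-1,3-oxazolidin-2-one | O=C1OC[C@@H](Cc2ccccc2)N1C(=O)[C@@H](C)C(=O)CC | intermediate
17 | (4R)-4-benzyl-3-[(2S,4S,5S,6S)-6-[(2S,3R,4R,5R,6R)-4-(acetyloxy)-2-methoxy-3,5,6-trimethyloxan-2-yl]-5-hydroxy-2,4-dimethyl-3-oxoheptanoyl]-1,3-oxazolidin-2-one | O=C1OC[C@@H](Cc2ccccc2)N1C(=O)[C@@H](C)C(=O)[C@@H](C)[C@H](O)[C@H](C)[C@]3(OC)O[C@H](C)[C@@H](C)[C@@H](OC(C)=O)[C@H]3C | intermediate
18 | keto lactone (enol form), (5S,6S)-6-{(1S)-1-[(2R,3R,4R,5R,6R)-4-(acetyloxy)-2-methoxy-3,5,6-trimethyloxan-2-yl]ethyl}-4-hydroxy-3,5-dimethyl-5,6-dihydro-2H-pyran-2-one | CC1=C(O)[C@@H](C)[C@H](OC1=O)[C@H](C)[C@]3(OC)O[C@H](C)[C@@H](C)[C@@H](OC(C)=O)[C@H]3C | intermediate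
19 | oxocarbenium triflate: 18 after loss of methoxide from C7 (tetrahydropyranylium, all other stereocentres as in 18) | CC1=C(O)[C@@H](C)[C@H](OC1=O)[C@H](C)C3=[O+][C@H](C)[C@@H](C)[C@@H](OC(C)=O)[C@H]3C.[O-]S(=O)(=O)C(F)(F)F | intermediate
20 | CNP0257416.1, (1R,3'R,4S,4'R,5'R,6S,6'R,7S,8S)-3',4,5',6,6',7-hexamethyl-3,5-dioxospiro[2-oxabicyclo[2.2.2]octane-8,2'-oxan]-4'-yl acetate (chain labels: 2S,4S,5R,6S,7S,8R,9R,10R,11R) | CC(=O)O[C@@H]1[C@H](C)[C@@H](C)O[C@@]2([C@@H]1C)[C@@H](C)[C@H]1OC(=O)[C@]2(C)C(=O)[C@H]1C | target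

## Step count and weak points

Total: 11 steps. Longest linear sequence: 9 steps (1, 2, 3, 4, 5, 7, 8, 10, 11).

**Most likely to fail, with fallbacks**

1. **Step 11 (cascade).** Two adjacent fully substituted carbons are joined. The oxocarbenium can instead lose a proton to an enol ether, which would then expel the allylic C9 acetate or the C5 lactone oxygen. O-alkylation of the enol is reversible but may stall. Fallback, from 17 back to 20: DMAP (0.2 equiv) in CH2Cl2 at 23 °C gives keto lactone 18, this time isolated, with release of the oxazolidinone. Me3SiCl/Et3N converts 18 into the trimethylsilyl enol ether F1. Catalytic Me3SiOSO2CF3 in CH2Cl2 at −78 °C then ionises the ketal, and the silyl enol ether closes the C2–C7 bond in an intramolecular Mukaiyama-type alkylation, giving 20 under kinetic control at low temperature.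

2. **Step 7 (lactonium / titanium enolate coupling).** Chloride can demethylate the lactonium ion, the C9 acetate can bridge to C7, and the carbenium carbon is hindered. Fallback, from 8 back to 14: a Reformatsky reagent from S-ethyl 2-bromopropanethioate and Zn (THF, 0 °C; not basic enough to eliminate the β-acetate) adds once to the lactone carbonyl and gives the hemiketal β-keto thioester F2 as a C6 epimer pair. HC(OMe)3/MeOH/pyridinium tosylate converts it into the methyl ketal thioester F3; the C6 epimers are separated and the unwanted one is re-equilibrated with DBU and recycled. Fukuyama reduction of F3 (Et3SiH, Pd/C, acetone) gives 14 without touching the acetate. Here C6 is set by separation and recycling instead of by the auxiliary.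

3. **Step 8 (partial reduction).** The acetate may be attacked, or the β,β-dialkoxy aldehyde may eliminate methanol. Fallback, from 13 back to 14: NaBH4 in THF–H2O at 0 °C reduces the thioimide to the primary alcohol F4 (acetate untouched, auxiliary recovered), and Dess–Martin periodinane/NaHCO3 in CH2Cl2 oxidises F4 to 14.

## Further compounds

F1 | step 11 | (5S,6S)-6-{(1S)-1-[(2R,3R,4R,5R,6R)-4-(acetyloxy)-2-methoxy-3,5,6-trimethyloxan-2-yl]ethyl}-3,5-dimethyl-4-[(trimethylsilyl)oxy]-5,6-dihydro-2H-pyran-2-one | CC1=C(O[Si](C)(C)C)[C@@H](C)[C@H](OC1=O)[C@H](C)[C@]3(OC)O[C@H](C)[C@@H](C)[C@@H](OC(C)=O)[C@H]3C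
F2 | step 7 | S-ethyl (2R)-2-[(2R,3R,4R,5R,6R)-4-(acetyloxy)-2-hydroxy-3,5,6-trimethyloxan-2-yl]propanethioate (wanted C6 epimer drawn) | CCSC(=O)[C@H](C)[C@]1(O)O[C@H](C)[C@@H](C)[C@@H](OC(C)=O)[C@H]1C
F3 | step 7 | S-ethyl (2R)-2-[(2R,3R,4R,5R,6R)-4-(acetyloxy)-2-methoxy-3,5,6-trimethyloxan-2-yl]propanethioate | CCSC(=O)[C@H](C)[C@]1(OC)O[C@H](C)[C@@H](C)[C@@H](OC(C)=O)[C@H]1C
F4 | step 8 | (2S)-2-[(2S,3R,4R,5R,6R)-4-(acetyloxy)-2-methoxy-3,5,6-trimethyloxan-2-yl]propan-1-ol | OC[C@H](C)[C@]1(OC)O[C@H](C)[C@@H](C)[C@@H](OC(C)=O)[C@H]1C
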